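**Retrosynthetic overview** (chain carbons are numbered C1–C7 from the guaiacyl ring)

1. Enabling feature: C1 is benzylic to the para-oxygenated guaiacyl ring and stands 1,5 to the oxygen on C5, with the C3 oxygen between them. C1 and O(C5) can therefore be tied into a temporary 2-aryl-tetrahydropyran and the C1–O bond later cut by benzylic hydrogenolysis.
2. Last disconnection: the ring C1–O bond and both O-benzyl groups, removed in one hydrogenolysis of a 2,4,6-trisubstituted tetrahydropyran-4-ol. Its axial hydroxyl (C3) comes from the cis-2,6-tetrahydropyran-4-one by equatorial hydride delivery.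
3. Key disconnection: the C1–C2 and C1–O bonds of that pyranone, by silyl enol ether Prins cyclization of O-benzylvanillin with the bis-silyl derivative of an (R)-β-hydroxy methyl ketone carrying C2–C7 and the syringyl ring.
4. That ketone comes from 4-allyl-2,6-dimethoxyphenol by benzylation, hydroboration, enantioselective Ir-catalysed allylation (sets C5, the only centre from external chirality) and Wacker oxidation.
5. Ring order: both arenes are bought; the only ring made is the tetrahydropyran (step 6), and it is opened again in step 8.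

Key step: step 6

Assumption: the (S)-configured bisphosphine is taken to give the (R)-carbinol 7, by analogy with the usual sense of this allylation for unbranched alkanols; if the sense is opposite, the other ligand enantiomer is used and nothing else changes.

**Step 1**
Reactants: 1 4-allyl-2,6-dimethoxyphenol
Product: 2 5-allyl-2-(benzyloxy)-1,3-dimethoxybenzene
Conditions: BnBr, K2CO3, DMF, rt
Reagents that add atoms: benzyl bromide, BrCc1ccccc1
Why: Williamson etherification of the acidic 2,6-dimethoxyphenol should be clean under carbonate base and masks the phenol with a group that leaves in the final hydrogenolysis; no stereocentre is formed.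

**Step 2**
Reactants: 2 5-allyl-2-(benzyloxy)-1,3-dimethoxybenzene
Product: 4 3-[4-(benzyloxy)-3,5-dimethoxyphenyl]propan-1-ol, via B-alkyl-9-BBN 3 (not isolated)
Conditions: 9-BBN, THF, 0 °C to rt; then NaOH, H2O2, 0 °C to rt
Reagents that add atoms: 9-borabicyclo[3.3.1]nonane, B1C2CCCC1CCC2 (its boron and carbons stay only in 3); hydrogen peroxide, OO (source of the hydroxyl oxygen of 4)
Why: Hydroboration–oxidation with the bulky 9-BBN places boron on the terminal carbon of the allyl group (anti-Markovnikov) and alkaline peroxide replaces it by hydroxyl while the benzyl ether is untouched; no stereocentre is formed.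

**Step 3**
Reactants: 4 3-[4-(benzyloxy)-3,5-dimethoxyphenyl]propan-1-ol; 5 allyl acetate (excess)
Product: 7 (3R)-1-[4-(benzyloxy)-3,5-dimethoxyphenyl]hex-5-en-3-ol, via 3-arylpropanal 6 (not isolated)
Conditions: [Ir(cod)Cl]2 (cat.), (S)-Cl,MeO-BIPHEP (cat.), 4-Cl-3-NO2-C6H3CO2H (cat.), Cs2CO3 (cat.), THF, 100 °C, sealed tube
Reagents that add atoms: none
Why: Iridium-catalysed transfer-hydrogenative carbonyl allylation (Krische allylation): the primary alcohol is dehydrogenated to aldehyde 6 while allyl acetate becomes a cyclometallated π-allyliridium nucleophile, and addition through a closed chair transition state under control of the chiral bisphosphine should set the carbinol centre (the future C5) as R.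

**Step 4**
Reactants: 7 (3R)-1-[4-(benzyloxy)-3,5-dimethoxyphenyl]hex-5-en-3-ol
Product: 8 (4R)-6-[4-(benzyloxy)-3,5-dimethoxyphenyl]-4-hydroxyhexan-2-one
Conditions: PdCl2 (cat.), CuCl (co-catalyst), O2 (1 atm), DMF–H2O, rt
Reagents that add atoms: water, O
Why: Tsuji–Wacker oxidation of the terminal alkene proceeds by Markovnikov hydroxypalladation to the methyl ketone, tolerates a free homoallylic hydroxyl and does not touch the carbinol centre.

**Step 5**
Reactants: 8 (4R)-6-[4-(benzyloxy)-3,5-dimethoxyphenyl]-4-hydroxyhexan-2-one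
Product: 9 (4R)-6-[4-(benzyloxy)-3,5-dimethoxyphenyl]-2,4-bis(trimethylsilyloxy)hex-1-ene
Conditions: LDA (2.2 equiv), TMSCl (2.5 equiv, internal quench), THF, −78 °C; non-aqueous work-up, used crude
Reagents that add atoms: chlorotrimethylsilane, C[Si](C)(C)Cl
Why: Kinetic deprotonation by LDA at −78 °C removes a proton from the unhindered methyl group rather than the C4 methylene, and the internal TMSCl quench traps both the alkoxide and the terminal enolate (kinetic silyl enol ether formation); the stereocentre is not involved.

**Step 6**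
Reactants: 9 (4R)-6-[4-(benzyloxy)-3,5-dimethoxyphenyl]-2,4-bis(trimethylsilyloxy)hex-1-ene; 10 4-(benzyloxy)-3-methoxybenzaldehyde (O-benzylvanillin)
Product: 12 (2R,6R)-2-[4-(benzyloxy)-3-methoxyphenyl]-6-{2-[4-(benzyloxy)-3,5-dimethoxyphenyl]ethyl}tetrahydropyran-4-one (2,6-cis), via oxocarbenium triflate 11 (not isolated)
Conditions: TMSOTf (cat.), CH2Cl2, −78 to −20 °C; aq. NaHCO3
Reagents that add atoms: none
Why: TMSOTf condenses the C5 silyl ether of 9 with aldehyde 10 (loss of hexamethyldisiloxane) to the (E)-oxocarbenium ion 11, whose terminal enol-ether carbon C2 attacks C1 and, after loss of the second silyl group, leaves the C3 ketone; this is a silyl enol ether Prins (Mukaiyama-type oxocarbenium) cyclization, with the union of hydroxy silyl enol ethers and aldehydes to cis-2,6-disubstituted tetrahydropyran-4-ones as the closest known reaction type. The tetrahydropyran closes in a 6-endo-trig mode through a chair transition state. The new C1 centre is controlled by the existing C5 centre: the C5 side chain and the aryl group of the (E)-oxocarbenium both sit equatorial, so the 2,6-cis ring should result, and any trans isomer or acyclic aldol adduct can re-ionise at the electron-rich benzylic C1–O bond and funnel into the same cis ring. The step needs regioselectivity for C2 over C4 (secured by the terminal, kinetically formed enol ether), chemoselectivity against Friedel–Crafts attack by the two electron-rich arenes (secured by the intramolecular and far more nucleophilic enol ether at low temperature) and integrity of C5 (secured because the C5–O bond is never broken). The para-alkoxy group that stabilises the oxocarbenium ion is the same feature that later allows the C1–O bond to be removed, and since C1 ends as a methylene group its configuration matters only for the shape of the ring.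

**Step 7**
Reactants: 12 (2R,6R)-2-[4-(benzyloxy)-3-methoxyphenyl]-6-{2-[4-(benzyloxy)-3,5-dimethoxyphenyl]ethyl}tetrahydropyran-4-one
Product: 13 (2R,4R,6R)-2-[4-(benzyloxy)-3-methoxyphenyl]-6-{2-[4-(benzyloxy)-3,5-dimethoxyphenyl]ethyl}tetrahydropyran-4-ol (4-OH axial, trans to both ring substituents)
Conditions: L-Selectride, THF, −78 °C; then H2O
Reagents that add atoms: none
Why: L-Selectride reduction of the conformationally locked cis-2,6-disubstituted pyranone: the bulky hydride approaches along the equatorial trajectory of the chair with both substituents equatorial, so the hydroxyl should end up axial (4R), which is the 1,3-syn relationship to the C5 oxygen and becomes the 3S carbinol of the target.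

**Step 8**
Reactants: 13 (2R,4R,6R)-2-[4-(benzyloxy)-3-methoxyphenyl]-6-{2-[4-(benzyloxy)-3,5-dimethoxyphenyl]ethyl}tetrahydropyran-4-ol
Product: 15 (3S,5R)-1-(4-hydroxy-3-methoxyphenyl)-7-(4-hydroxy-3,5-dimethoxyphenyl)heptane-3,5-diol, via bis-phenol tetrahydropyranol 14 (not isolated)
Conditions: H2 (4 bar), Pd(OH)2/C, HCl (cat.), EtOH, rt
Reagents that add atoms: none
Why: Palladium-catalysed hydrogenolysis cleaves the two benzyl aryl ethers and then, assisted by a trace of acid and the para-hydroxyl freed in 14, the benzylic ring C–O bond at C1, which turns the ring oxygen into the C5 hydroxyl and C1 into a methylene group without touching the C3 or C5 centres.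

**Compound list**

1 | 4-allyl-2,6-dimethoxyphenol | C=CCc1cc(OC)c(O)c(OC)c1 | starting material
2 | 5-allyl-2-(benzyloxy)-1,3-dimethoxybenzene | C=CCc1cc(OC)c(OCc2ccccc2)c(OC)c1 | intermediate
3 | 9-{3-[4-(benzyloxy)-3,5-dimethoxyphenyl]propyl}-9-borabicyclo[3.3.1]nonane | COc1cc(CCCB2C3CCCC2CCC3)cc(OC)c1OCc1ccccc1 | intermediate (not isolated)
4 | 3-[4-(benzyloxy)-3,5-dimethoxyphenyl]propan-1-ol | COc1cc(CCCO)cc(OC)c1OCc1ccccc1 | intermediate
5 | allyl acetate | CC(=O)OCC=C | starting material
6 | 3-[4-(benzyloxy)-3,5-dimethoxyphenyl]propanal | COc1cc(CCC=O)cc(OC)c1OCc1ccccc1 | intermediate (not isolated)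
7 | (3R)-1-[4-(benzyloxy)-3,5-dimethoxyphenyl]hex-5-en-3-ol | C=CC[C@H](O)CCc1cc(OC)c(OCc2ccccc2)c(OC)c1 | intermediate
8 | (4R)-6-[4-(benzyloxy)-3,5-dimethoxyphenyl]-4-hydroxyhexan-2-one | CC(=O)C[C@H](O)CCc1cc(OC)c(OCc2ccccc2)c(OC)c1 | intermediate
9 | (4R)-6-[4-(benzyloxy)-3,5-dimethoxyphenyl]-2,4-bis(trimethylsilyloxy)hex-1-ene | C=C(O[Si](C)(C)C)C[C@H](O[Si](C)(C)C)CCc1cc(OC)c(OCc2ccccc2)c(OC)c1 | intermediate
10 | 4-(benzyloxy)-3-methoxybenzaldehyde | COc1cc(C=O)ccc1OCc1ccccc1 | starting material
11 | (E)-[4-(benzyloxy)-3-methoxybenzylidene]{(3R)-1-[4-(benzyloxy)-3,5-dimethoxyphenyl]-5-(trimethylsilyloxy)hex-5-en-3-yl}oxonium triflate | C=C(O[Si](C)(C)C)C[C@H]([O+]=Cc1ccc(OCc2ccccc2)c(OC)c1)CCc1cc(OC)c(OCc2ccccc2)c(OC)c1.[O-]S(=O)(=O)C(F)(F)F | intermediate (not isolated)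
12 | (2R,6R)-2-[4-(benzyloxy)-3-methoxyphenyl]-6-{2-[4-(benzyloxy)-3,5-dimethoxyphenyl]ethyl}tetrahydropyran-4-one | O=C1C[C@H](c2ccc(OCc3ccccc3)c(OC)c2)O[C@H](CCc2cc(OC)c(OCc3ccccc3)c(OC)c2)C1 | intermediate
13 | (2R,4R,6R)-2-[4-(benzyloxy)-3-methoxyphenyl]-6-{2-[4-(benzyloxy)-3,5-dimethoxyphenyl]ethyl}tetrahydropyran-4-ol | O[C@H]1C[C@H](c2ccc(OCc3ccccc3)c(OC)c2)O[C@H](CCc2cc(OC)c(OCc3ccccc3)c(OC)c2)C1 | intermediate
14 | (2R,4R,6R)-2-(4-hydroxy-3-methoxyphenyl)-6-[2-(4-hydroxy-3,5-dimethoxyphenyl)ethyl]tetrahydropyran-4-ol | O[C@H]1C[C@H](c2ccc(O)c(OC)c2)O[C@H](CCc2cc(OC)c(O)c(OC)c2)C1 | intermediate (not isolated)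
15 | (3S,5R)-1-(4-hydroxy-3-methoxyphenyl)-7-(4-hydroxy-3,5-dimethoxyphenyl)heptane-3,5-diol | COc1cc(CC[C@H](O)C[C@H](O)CCc2cc(OC)c(O)c(OC)c2)ccc1O | target

**Step count and risks**

Total step count: 8. Longest linear sequence: 8 steps (1 to 15); 5 and 10 enter as purchased materials.

Steps most likely to fail:

Step 6. The ring closure may be outrun by intermolecular aldol addition or by protodesilylation of the enol ether, so that the oxocarbenium ion is not intercepted intramolecularly. The fallback sets out from 9 and separates bond formation from ring closure. A deliberate Mukaiyama aldol addition of 9 to 10 (BF3·OEt2, CH2Cl2, −78 °C, aqueous work-up) should give the acyclic aldol (5R)-1-[4-(benzyloxy)-3-methoxyphenyl]-7-[4-(benzyloxy)-3,5-dimethoxyphenyl]-1,5-dihydroxyheptan-3-one F1 as a mixture of C1 epimers. Acid-catalysed cyclodehydration (cat. TsOH, CH2Cl2, rt) ionises only the para-alkoxybenzylic C1–OH and lets the C5 hydroxyl close the ring under thermodynamic control, which returns to the route at 12.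

Step 8. Hydrogenolysis may stop after O-debenzylation with the ring C1–O bond intact, or acid-induced ionisation at C1 may lead to elimination towards C2. The fallback sets out from 13 and opens the ring before the benzyl groups are removed. Ionic hydrogenation (Et3SiH, TFA, CH2Cl2, −20 °C, then K2CO3/MeOH to cleave any trifluoroacetate) should give (3S,5R)-1-[4-(benzyloxy)-3-methoxyphenyl]-7-[4-(benzyloxy)-3,5-dimethoxyphenyl]heptane-3,5-diol F2. Neutral hydrogenolysis (H2, Pd/C, EtOAc–MeOH) then returns to the route at 15.

Step 7. Facial discrimination in the hydride delivery may be insufficient; competing axial attack would give the equatorial alcohol and hence the 3,5-anti diol. The fallback sets out from 12 and sets C3 in the open chain instead of on the ring. Hydrogenolysis of the ketone (H2, Pd(OH)2/C, cat. HCl, EtOH) should open the ring and remove both benzyl groups to give (5R)-5-hydroxy-1-(4-hydroxy-3-methoxyphenyl)-7-(4-hydroxy-3,5-dimethoxyphenyl)heptan-3-one F3. Narasaka–Prasad reduction (excess Et2BOMe, NaBH4, THF–MeOH, −78 °C) then delivers hydride to the boron chelate of the C5 hydroxyl and the C3 ketone to give the 1,3-syn diol, returning to the route at 15.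

**Further compounds**

F1 | step 6 | (5R)-1-[4-(benzyloxy)-3-methoxyphenyl]-7-[4-(benzyloxy)-3,5-dimethoxyphenyl]-1,5-dihydroxyheptan-3-one (C1 epimers) | COc1cc(C(O)CC(=O)C[C@H](O)CCc2cc(OC)c(OCc3ccccc3)c(OC)c2)ccc1OCc1ccccc1
F2 | step 8 | (3S,5R)-1-[4-(benzyloxy)-3-methoxyphenyl]-7-[4-(benzyloxy)-3,5-dimethoxyphenyl]heptane-3,5-diol | COc1cc(CC[C@H](O)C[C@H](O)CCc2cc(OC)c(OCc3ccccc3)c(OC)c2)ccc1OCc1ccccc1
F3 | step 7 | (5R)-5-hydroxy-1-(4-hydroxy-3-methoxyphenyl)-7-(4-hydroxy-3,5-dimethoxyphenyl)heptan-3-one | COc1cc(CCC(=O)C[C@H](O)CCc2cc(OC)c(O)c(OC)c2)ccc1O
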